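**Retrosynthetic overview**
- The strategy rests on the pentasubstituted benzene ring, numbered from the side-chain carbon C1 (C2–OH, C3–OMe, C4–Me, C5–OMe, C6–H). Its C1–C2–C3 edge has the carbon and oxygen pattern of a 4-methoxyacetoacetate, and its C4–C5–C6 edge that of 2-methoxy-3-oxobutanal. The one free hydroxyl (C2) is therefore the former keto group and needs no later differentiation from the two methyl ethers.
- Key disconnection: the C3–C4 and C1–C6 bonds, made in one TiCl4-mediated formal [3+3] cyclocondensation of a 1,3-bis(silyloxy)diene (from methyl 4-methoxyacetoacetate) with a β-keto acetal (from methoxyacetone and trimethyl orthoformate). The benzene ring is the only ring and is formed in this step.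
- Side chain: the ester carbon on C1 becomes the 1,1-disubstituted alkene carbon (ester → methyl ketone → 1-arylethenyl triflate). An asymmetric Ni/Cr coupling with 4-methylpent-3-enal forms the carbinol C–C bond and sets the (S) centre. Tigloylation and removal of the phenol protecting group finish the route.

Key step: step 5

Assumption: the (R)-configured oxazoline–sulfonamide ligand of step 11 is taken to deliver the alkenyl group to the Re face of the aldehyde, the face that leads to the (3S)-carbinol; should Mosher ester analysis show the opposite sense, its enantiomer is used with no other change.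

**Step 1**
Reactants: 1 methyl 4-methoxy-3-oxobutanoate (methyl 4-methoxyacetoacetate)
Product: 2 methyl (2Z)-4-methoxy-3-(trimethylsilyloxy)but-2-enoate
Conditions: Me3SiCl, Et3N, toluene, 0 → 20 °C; filtration, distillation
Reagents that add atoms: chlorotrimethylsilane, C[Si](C)(C)Cl
Why: Amine-mediated O-silylation of the enolised β-keto ester (silyl enol ether formation) is the standard first stage towards 1,3-bis(silyloxy)dienes, and the double-bond geometry (drawn Z) is of no consequence because it is lost in step 2.

**Step 2**
Reactants: 2 methyl (2Z)-4-methoxy-3-(trimethylsilyloxy)but-2-enoate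
Product: 3 (1E,3Z)-1,4-dimethoxy-1,3-bis(trimethylsilyloxy)buta-1,3-diene
Conditions: LiN(iPr)2, THF, −78 °C; Me3SiCl, −78 → 20 °C; hexane, filtration under argon, used crude
Reagents that add atoms: chlorotrimethylsilane, C[Si](C)(C)Cl
Why: γ-Deprotonation of the silyl enol ether gives the extended ester enolate, which is silylated on oxygen to the bis(silyloxy)diene (second stage of the Chan diene synthesis); the geometry drawn is the expected one and has no bearing on the arene.

**Step 3**
Reactants: 4 methoxyacetone (1-methoxypropan-2-one)
Product: 5 (Z)-1-methoxy-2-(trimethylsilyloxy)prop-1-ene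
Conditions: Me3SiCl, Et3N, DMF, 80 °C; pentane extraction, fractional distillation
Reagents that add atoms: chlorotrimethylsilane, C[Si](C)(C)Cl
Why: Silyl enol ether formation under equilibrating (House) conditions should favour the more substituted enol ether on the methoxy-bearing carbon, and distillation removes any terminal regioisomer.

**Step 4**
Reactants: 5 (Z)-1-methoxy-2-(trimethylsilyloxy)prop-1-ene; 6 trimethyl orthoformate
Product: 7 3,4,4-trimethoxybutan-2-one (racemic)
Conditions: Me3SiOTf (5 mol %), CH2Cl2, −78 °C
Reagents that add atoms: none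
Why: The silyl triflate ionises the orthoformate to the dimethoxycarbenium ion, which the enol ether attacks at its methoxy-bearing carbon (Mukaiyama-type alkylation of a silyl enol ether under Noyori conditions) to give the β-keto acetal.

**Step 5**
Reactants: 3 (1E,3Z)-1,4-dimethoxy-1,3-bis(trimethylsilyloxy)buta-1,3-diene; 7 3,4,4-trimethoxybutan-2-one
Product: 10 methyl 2-hydroxy-3,5-dimethoxy-4-methylbenzoate, via open-chain aldol adduct 8 (not isolated), via cyclised keto ester 9 (not isolated)
Conditions: 7, TiCl4 (1.0 equiv), 4 Å molecular sieves, CH2Cl2, −78 °C; 3 (1.2 equiv), −78 °C; TiCl4 (1.0 equiv), −78 → 20 °C; aq. HCl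
Reagents that add atoms: none
Why: TiCl4 holds 7 as the five-membered chelate of its ketone oxygen and the neighbouring methoxy group, and the terminal carbon of diene 3 (the more nucleophilic of its two carbon sites) adds to this activated ketone in a Mukaiyama aldol reaction, forming the C3–C4 bond and giving 8. The second portion of TiCl4 then ionises the dimethyl acetal, and the central carbon of the remaining β-keto ester enol derivative closes onto the oxocarbenium carbon in a 6-(enolendo)-exo-trig cyclisation that forms the C1–C6 bond and the six-membered ring of 9. E1cB-type loss of methanol from C6 and of water from C4, each β to the ring ketone, followed by enolisation gives the benzene ring of 10, while the methoxy groups on C3 and C5 (α and γ to the ketone, not β-leaving groups) stay in place. The closest known reaction type is the TiCl4-mediated formal [3+3] cyclocondensation of 1,3-bis(silyloxy)buta-1,3-dienes with β-keto acetals and related masked 1,3-dicarbonyl compounds to give salicylates. No stereocentre survives, so the diastereomer mixtures of 7, 8 and 9 converge on one arene. The step needs the terminal diene carbon to bond to the ketone carbon and the central carbon to the acetal carbon, whereas a β-keto acetal without the α-methoxy group would be expected to react first at the acetal carbon; the order is to be secured by chelation activation of the α-methoxy ketone, by the slow ionisation of an acetal whose neighbouring carbon carries a methoxy and an acyl group, and by the staged addition that leaves no free Lewis acid until the aldol addition is over.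

**Step 6**
Reactants: 10 methyl 2-hydroxy-3,5-dimethoxy-4-methylbenzoate
Product: 11 methyl 3,5-dimethoxy-2-(methoxymethoxy)-4-methylbenzoate
Conditions: NaH, DMF, 0 °C; MOMCl, 0 → 20 °C
Reagents that add atoms: chloromethyl methyl ether, COCCl
Why: Williamson etherification of the fully deprotonated, hydrogen-bonded phenol gives the methoxymethyl ether, which withstands the Grignard, amide-base and chromium steps and cannot migrate to an enolate oxygen.

**Step 7**
Reactants: 11 methyl 3,5-dimethoxy-2-(methoxymethoxy)-4-methylbenzoate
Product: 12 N,3,5-trimethoxy-2-(methoxymethoxy)-N,4-dimethylbenzamide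
Conditions: MeNH(OMe)·HCl, iPrMgCl, THF, −20 → 0 °C
Reagents that add atoms: N,O-dimethylhydroxylamine hydrochloride, CNOC.Cl
Why: The chloromagnesium amide made in the flask acylates on the methyl ester (Weinreb amide formation by magnesium amide aminolysis), a reaction that tolerates ortho-substituted benzoates.

**Step 8**
Reactants: 12 N,3,5-trimethoxy-2-(methoxymethoxy)-N,4-dimethylbenzamide
Product: 13 1-[3,5-dimethoxy-2-(methoxymethoxy)-4-methylphenyl]ethan-1-one
Conditions: MeMgBr, THF, 0 °C; aq. NH4Cl
Reagents that add atoms: methylmagnesium bromide, C[Mg]Br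
Why: Weinreb ketone synthesis, in which the chelated tetrahedral magnesium adduct stops the addition at the ketone stage.

**Step 9**
Reactants: 13 1-[3,5-dimethoxy-2-(methoxymethoxy)-4-methylphenyl]ethan-1-one
Product: 14 1-[3,5-dimethoxy-2-(methoxymethoxy)-4-methylphenyl]ethenyl trifluoromethanesulfonate
Conditions: KN(SiMe3)2, THF, −78 °C; PhNTf2, −78 → 0 °C
Reagents that add atoms: N-phenylbis(trifluoromethanesulfonimide), O=S(=O)(N(c1ccccc1)S(=O)(=O)C(F)(F)F)C(F)(F)F
Why: The methyl group is the only enolisable site, so deprotonation and O-sulfonylation of the potassium enolate (enol triflate formation) can only give the 1-arylethenyl triflate.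

**Step 10**
Reactants: 15 4-methylpent-3-en-1-ol
Product: 16 4-methylpent-3-enal
Conditions: Dess–Martin periodinane, NaHCO3, CH2Cl2, 0 °C; short silica plug, used at once
Reagents that add atoms: none
Why: Dess–Martin oxidation under bicarbonate buffer is mild and non-basic enough to deliver the β,γ-unsaturated aldehyde without migration of the double bond into conjugation.

**Step 11**
Reactants: 14 1-[3,5-dimethoxy-2-(methoxymethoxy)-4-methylphenyl]ethenyl trifluoromethanesulfonate; 16 4-methylpent-3-enal
Product: 17 (3S)-2-[3,5-dimethoxy-2-(methoxymethoxy)-4-methylphenyl]-6-methylhepta-1,5-dien-3-ol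
Conditions: CrCl2 (3 equiv), N-[2-[(4R)-4-isopropyl-4,5-dihydro-1,3-oxazol-2-yl]-6-methylphenyl]methanesulfonamide (3.3 equiv), Et3N (3.3 equiv), THF, 20 °C; NiCl2 (5 mol %), 14, 16 (1.5 equiv), 20 °C
Reagents that add atoms: none
Why: In this asymmetric Nozaki–Hiyama–Kishi coupling zerovalent nickel inserts into the C–OTf bond, transmetalation gives an alkenyl species of trivalent chromium that carries the chiral sulfonamide ligand, and this adds to the chromium-bound aldehyde on its Re face (by the assumption above) to set the (3S) centre, with the methoxymethyl ether, both alkenes and the acid-sensitive aldehyde left untouched under these neutral conditions.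

**Step 12**
Reactants: 17 (3S)-2-[3,5-dimethoxy-2-(methoxymethoxy)-4-methylphenyl]-6-methylhepta-1,5-dien-3-ol
Product: 18 (3S)-2-[3,5-dimethoxy-2-(methoxymethoxy)-4-methylphenyl]-6-methylhepta-1,5-dien-3-yl (2E)-2-methylbut-2-enoate
Conditions: tigloyl chloride, pyridine, 4-(dimethylamino)pyridine (10 mol %), CH2Cl2, 0 → 20 °C
Reagents that add atoms: (2E)-2-methylbut-2-enoyl chloride, C/C=C(\C)C(=O)Cl
Why: Nucleophile-catalysed acylation of the secondary alcohol leaves the C–O bond of the stereocentre untouched (retention), and pyridine in place of a trialkylamine avoids deconjugation of the acyl chloride through a vinylketene.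

**Step 13**
Reactants: 18 (3S)-2-[3,5-dimethoxy-2-(methoxymethoxy)-4-methylphenyl]-6-methylhepta-1,5-dien-3-yl (2E)-2-methylbut-2-enoate
Product: 20 (3S)-2-(2-hydroxy-3,5-dimethoxy-4-methylphenyl)-6-methylhepta-1,5-dien-3-yl (2E)-2-methylbut-2-enoate, via aryl trimethylsilyl ether 19 (not isolated)
Conditions: Me3SiOTf, 2,2'-bipyridyl, MeCN, 0 °C; then H2O
Reagents that add atoms: none
Why: The silyl triflate–bipyridyl pair converts the aryl methoxymethyl ether into the aryl silyl ether under buffered aprotic conditions and water then frees the phenol (Fujioka-type acetal cleavage), which should spare the allylic tiglate, the trisubstituted alkene, the styrene unit and the stereocentre.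

**Compound list**
1 | methyl 4-methoxy-3-oxobutanoate (methyl 4-methoxyacetoacetate) | COCC(=O)CC(=O)OC | starting material
2 | methyl (2Z)-4-methoxy-3-(trimethylsilyloxy)but-2-enoate | COC/C(O[Si](C)(C)C)=C/C(=O)OC | intermediate
3 | (1E,3Z)-1,4-dimethoxy-1,3-bis(trimethylsilyloxy)buta-1,3-diene | CO/C=C(O[Si](C)(C)C)/C=C(\OC)O[Si](C)(C)C | intermediate
4 | methoxyacetone (1-methoxypropan-2-one) | COCC(C)=O | starting material
5 | (Z)-1-methoxy-2-(trimethylsilyloxy)prop-1-ene | CO/C=C(/C)O[Si](C)(C)C | intermediate
6 | trimethyl orthoformate | COC(OC)OC | starting material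
7 | 3,4,4-trimethoxybutan-2-one (racemic) | CC(=O)C(OC)C(OC)OC | intermediate
8 | methyl 5-hydroxy-4,6,7,7-tetramethoxy-5-methyl-3-oxoheptanoate (diastereomer mixture; held in the flask as its titanium alkoxide and enol derivative, drawn in the neutral keto form) | COC(=O)CC(=O)C(OC)C(C)(O)C(OC)C(OC)OC | intermediate
9 | methyl 4-hydroxy-3,5,6-trimethoxy-4-methyl-2-oxocyclohexane-1-carboxylate (diastereomer mixture) | COC(=O)C1C(OC)C(OC)C(C)(O)C(OC)C1=O | intermediate
10 | methyl 2-hydroxy-3,5-dimethoxy-4-methylbenzoate | COC(=O)c1cc(OC)c(C)c(OC)c1O | intermediate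
11 | methyl 3,5-dimethoxy-2-(methoxymethoxy)-4-methylbenzoate | COCOc1c(OC)c(C)c(OC)cc1C(=O)OC | intermediate
12 | N,3,5-trimethoxy-2-(methoxymethoxy)-N,4-dimethylbenzamide | COCOc1c(OC)c(C)c(OC)cc1C(=O)N(C)OC | intermediate
13 | 1-[3,5-dimethoxy-2-(methoxymethoxy)-4-methylphenyl]ethan-1-one | COCOc1c(OC)c(C)c(OC)cc1C(C)=O | intermediate
14 | 1-[3,5-dimethoxy-2-(methoxymethoxy)-4-methylphenyl]ethenyl trifluoromethanesulfonate | COCOc1c(OC)c(C)c(OC)cc1C(=C)OS(=O)(=O)C(F)(F)F | intermediate
15 | 4-methylpent-3-en-1-ol | CC(C)=CCCO | starting material
16 | 4-methylpent-3-enal | CC(C)=CCC=O | intermediate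
17 | (3S)-2-[3,5-dimethoxy-2-(methoxymethoxy)-4-methylphenyl]-6-methylhepta-1,5-dien-3-ol | C=C(c1cc(OC)c(C)c(OC)c1OCOC)[C@H](CC=C(C)C)O | intermediate
18 | (3S)-2-[3,5-dimethoxy-2-(methoxymethoxy)-4-methylphenyl]-6-methylhepta-1,5-dien-3-yl (2E)-2-methylbut-2-enoate | C=C(c1cc(OC)c(C)c(OC)c1OCOC)[C@H](CC=C(C)C)OC(=O)/C(C)=C/C | intermediate
19 | (3S)-2-[3,5-dimethoxy-4-methyl-2-(trimethylsilyloxy)phenyl]-6-methylhepta-1,5-dien-3-yl (2E)-2-methylbut-2-enoate | C=C(c1cc(OC)c(C)c(OC)c1O[Si](C)(C)C)[C@H](CC=C(C)C)OC(=O)/C(C)=C/C | intermediate
20 | (3S)-2-(2-hydroxy-3,5-dimethoxy-4-methylphenyl)-6-methylhepta-1,5-dien-3-yl (2E)-2-methylbut-2-enoate | C=C(c1cc(OC)c(C)c(OC)c1O)[C@H](CC=C(C)C)OC(=O)/C(C)=C/C | target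

**Step count**
Total: 13 steps. Longest linear sequence: 10 steps (steps 1, 2, 5, 6, 7, 8, 9, 11, 12, 13).

**Steps most likely to fail**

Step 5. The process at risk is a reversal of the order of the two carbon–carbon bond formations: attack of the terminal diene carbon on the acetal carbon first would give the 6-methyl isomer in place of 10. Stalling at the stage of 9 without aromatisation is a lesser risk. The regiochemistry of 10 is to be checked by the long-range coupling of the ring proton to the ester carbonyl carbon before the route goes on. The fallback sets out from 1 and 7 and comes back at 10; it turns the order of bond formation round on purpose and makes it stepwise. Acid hydrolysis of 7 (aq. HCl, THF, 20 °C) gives 2-methoxy-3-oxobutanal F1. Under Knoevenagel conditions (piperidinium acetate, toluene, reflux with removal of water) F1 condenses through its aldehyde carbon with the most acidic carbon of 1 to give methyl 4-methoxy-2-(2-methoxyacetyl)-5-oxohex-2-enoate F2, which fixes the C1–C6 bond. NaOMe in MeOH then brings about the intramolecular aldol condensation of the methoxy-bearing γ-carbon onto the methyl ketone (C3–C4 bond), and loss of water with enolisation leads to 10. In this sequence the regiochemistry rests on classical reactivity: active methylene with aldehyde first, six-ring aldol second.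

Step 11. The processes at risk are poor facial selectivity (or an unexpected sense of induction) in the addition of the alkenylchromium species to the aldehyde, and amine-induced migration of the double bond of 16 into conjugation before coupling. The fallback sets out from 17 of insufficient enantiomeric purity and comes back at 17; such material is also available from 14 and 16 with CrCl2 and catalytic NiCl2 in DMF without ligand. Oxidation with Dess–Martin periodinane and NaHCO3 gives 2-[3,5-dimethoxy-2-(methoxymethoxy)-4-methylphenyl]-6-methylhepta-1,5-dien-3-one F3. Corey–Bakshi–Shibata reduction with (R)-1-methyl-3,3-diphenyltetrahydro-1H,3H-pyrrolo[1,2-c][1,3,2]oxazaborole and catecholborane in toluene at −78 °C returns 17. With the 1-arylethenyl group as the large and the CH2 group as the small substituent, the (R)-catalyst is predicted to give the (3S)-alcohol.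

Step 13. The process at risk is loss or migration of the allylic tiglate, or attack on the conjugated ester, during the Lewis-acidic cleavage of the acetal. The fallback sets out from 17 and comes back at 20; it removes the acetal before any ester is in place. Me3SiOTf and 2,2'-bipyridyl in MeCN convert 17 in the flask into (3S)-2-[3,5-dimethoxy-4-methyl-2-(trimethylsilyloxy)phenyl]-6-methyl-3-(trimethylsilyloxy)hepta-1,5-diene F4, and water then K2CO3 in MeOH gives (3S)-2-(2-hydroxy-3,5-dimethoxy-4-methylphenyl)-6-methylhepta-1,5-dien-3-ol F5. Acylation of both hydroxyl groups with tigloyl chloride, pyridine and 4-(dimethylamino)pyridine gives (3S)-2-{3,5-dimethoxy-4-methyl-2-[(2E)-2-methylbut-2-enoyloxy]phenyl}-6-methylhepta-1,5-dien-3-yl (2E)-2-methylbut-2-enoate F6. The more labile aryl ester is then cleaved selectively by ammonolysis (NH3 in MeOH, 0 °C) to give 20.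

**Further compounds**
F1 | step 5 | 2-methoxy-3-oxobutanal (racemic, in equilibrium with its enol) | CC(=O)C(OC)C=O
F2 | step 5 | methyl 4-methoxy-2-(2-methoxyacetyl)-5-oxohex-2-enoate (racemic, alkene isomer mixture) | COCC(=O)C(=CC(OC)C(C)=O)C(=O)OC
F3 | step 11 | 2-[3,5-dimethoxy-2-(methoxymethoxy)-4-methylphenyl]-6-methylhepta-1,5-dien-3-one | C=C(c1cc(OC)c(C)c(OC)c1OCOC)C(=O)CC=C(C)C
F4 | step 13 | (3S)-2-[3,5-dimethoxy-4-methyl-2-(trimethylsilyloxy)phenyl]-6-methyl-3-(trimethylsilyloxy)hepta-1,5-diene | C=C(c1cc(OC)c(C)c(OC)c1O[Si](C)(C)C)[C@H](CC=C(C)C)O[Si](C)(C)C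
F5 | step 13 | (3S)-2-(2-hydroxy-3,5-dimethoxy-4-methylphenyl)-6-methylhepta-1,5-dien-3-ol | C=C(c1cc(OC)c(C)c(OC)c1O)[C@H](CC=C(C)C)O
F6 | step 13 | (3S)-2-{3,5-dimethoxy-4-methyl-2-[(2E)-2-methylbut-2-enoyloxy]phenyl}-6-methylhepta-1,5-dien-3-yl (2E)-2-methylbut-2-enoate | C=C(c1cc(OC)c(C)c(OC)c1OC(=O)/C(C)=C/C)[C@H](CC=C(C)C)OC(=O)/C(C)=C/C
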